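**Strategy**

Everything rests on cutting the C9–C10 bond of ring B (labdane numbering). The target carries a quaternary C10 with an oxidised carbon (C20, CH2OAc) bonded to C9, which sits beside the C8(17) exocyclic methylene: the imprint of an enol ether β-carbon joined to the γ-carbon of an allylsilane. Anodic oxidation of a ring A methoxymethylidene ester bearing a (Z)-trisubstituted allylsilane on C5 closes ring B in one operation, sets C9 and C10, unveils the C8(17) methylene and leaves C20 as a dimethyl acetal. The precursor is a cyclohexane with the C4 methyl/ester centre, the C10=C20 enol ether and a chloride at C12 for the later butenolide coupling.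

Key step: step 9

**Remarks and assumptions**

- Labdane numbering (C1–C20) is used for positions in all intermediates.
- The ring-closure substrate was checked against the target and needed no correction of configuration or skeleton. C4 (methyl α, ester β) and C5 (H α) map onto 4S,5R of the target. The (Z)-allylsilane (CH2SiMe3 cis to C11, C7 trans to C11) is the geometry that puts C11 equatorial in a chair closure.
- Design change 1: C12 carries a chloride in place of a protected alcohol. It is inert to base and at the anode, and is exchanged for iodide just before the zinc insertion, so no deprotection is needed.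
- Design change 2: the enol ether is made before the C4 methylation. No ketal is needed, no acid meets the allylsilane, and C5 is flanked by two exocyclic double bonds during the methylation.
- Design change 3: the allylsilane geometry is taken from a dihydrofuran ring, not from an olefination.
- Assumption: CuH delivers hydride to the ester-bearing carbon (β to the ketone), with the sense of induction known for 3-alkylcyclohexenones. If the sense is opposite, the antipodal ligand is used.
- The enol ether in 16–18 is expected as an E/Z mixture and is used as such.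
- Compounds 1, 2, 6, 12, 15 and 24 are taken as commercially available.

**Route**

Step 1
Reactants: 1 2,3-dihydrofuran; 2 oxirane
Product: 5 tert-butyl[2-(4,5-dihydrofuran-2-yl)ethoxy]dimethylsilane, via 5-lithio-2,3-dihydrofuran 3 (not isolated), via lithium 2-(4,5-dihydrofuran-2-yl)ethanolate 4 (not isolated)
Conditions: t-BuLi, THF/pentane, −78 → 0 °C; 2, −78 °C → rt; TBSCl, 0 °C → rt
Reagents that add atoms: 2 oxirane, C1CO1; tert-butyldimethylsilyl chloride, CC(C)(C)[Si](C)(C)Cl
Why: α-Lithiation of the cyclic enol ether at the oxygen-bearing vinylic carbon gives a vinyllithium that opens oxirane by SN2 attack (epoxide opening by an organolithium), and the lithium alkoxide is silylated in the same flask, so the C6–C7–C8 unit is assembled with C8 still held as the ring enol ether carbon.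

Step 2
Reactants: 5 tert-butyl[2-(4,5-dihydrofuran-2-yl)ethoxy]dimethylsilane; 6 (trimethylsilyl)methylmagnesium chloride
Product: 7 (3Z)-6-[(tert-butyldimethylsilyl)oxy]-4-[(trimethylsilyl)methyl]hex-3-en-1-ol
Conditions: 6 (excess), Ni(PPh3)2Cl2 (5 mol%), toluene, 80 °C; aq. NH4Cl
Reagents that add atoms: 6 (trimethylsilyl)methylmagnesium chloride, C[Si](C)(C)C[Mg]Cl
Why: Nickel-catalysed Kumada-type cross-coupling of the Grignard reagent (no β-hydrogen) with the enol ether C–O bond opens the ring with retention at the vinylic carbon, so CH2SiMe3 takes the place of oxygen cis to the ring-derived CH2CH2OH arm (C11–C12) and the (Z)-allylsilane with C7 trans to C11 should result with its geometry fixed by the ring.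

Step 3
Reactants: 7 (3Z)-6-[(tert-butyldimethylsilyl)oxy]-4-[(trimethylsilyl)methyl]hex-3-en-1-ol
Product: 9 tert-butyl{[(3Z)-6-chloro-3-[(trimethylsilyl)methyl]hex-3-en-1-yl]oxy}dimethylsilane, via mesylate 8 (not isolated)
Conditions: MsCl, Et3N, CH2Cl2, 0 °C; LiCl, DMF, rt → 40 °C
Reagents that add atoms: lithium chloride, [Li+].[Cl-]
Why: Sulfonylation of the primary alcohol and SN2 displacement of the mesylate by chloride in a polar aprotic, non-acidic medium leave the allylsilane and the silyl ether untouched and install the robust placeholder for the later C12 iodide.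

Step 4
Reactants: 9 tert-butyl{[(3Z)-6-chloro-3-[(trimethylsilyl)methyl]hex-3-en-1-yl]oxy}dimethylsilane
Product: 10 (3Z)-6-chloro-3-[(trimethylsilyl)methyl]hex-3-en-1-ol
Conditions: Bu4NF, AcOH, THF, 0 °C → rt
Reagents that add atoms: none
Why: Fluoride-mediated cleavage of the O–Si bond (silyl ether deprotection) under buffered conditions should spare the far less fluorophilic C–Si bond of the allylsilane and the primary chloride.

Step 5
Reactants: 10 (3Z)-6-chloro-3-[(trimethylsilyl)methyl]hex-3-en-1-ol
Product: 11 (3Z)-6-chloro-1-iodo-3-[(trimethylsilyl)methyl]hex-3-ene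
Conditions: PPh3, I2, imidazole, CH2Cl2, 0 °C (phosphine–iodine adduct pre-formed, alcohol added last)
Reagents that add atoms: iodine, II
Why: Appel-type iodination converts the primary alcohol into the iodide by SN2 displacement of the oxyphosphonium group, and pre-forming the phosphine–iodine adduct keeps free iodine away from the allylsilane.

Step 6
Reactants: 12 methyl 3-oxocyclohex-1-ene-1-carboxylate; 11 (3Z)-6-chloro-1-iodo-3-[(trimethylsilyl)methyl]hex-3-ene
Product: 14 methyl (1R,2S)-2-{(3Z)-6-chloro-3-[(trimethylsilyl)methyl]hex-3-en-1-yl}-3-oxocyclohexane-1-carboxylate, via silyl enol ether 13 (not isolated)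
Conditions: Cu(OAc)2·H2O (3 mol%), (R)-DTBM-SEGPHOS (3 mol%), PhMe2SiH, toluene, 0 °C; then 11, Bu4N[Ph3SiF2] (1.0 equiv), CH2Cl2, −20 °C → rt
Reagents that add atoms: 11 (3Z)-6-chloro-1-iodo-3-[(trimethylsilyl)methyl]hex-3-ene, ICC/C(C[Si](C)(C)C)=C/CCCl
Why: Ligand-controlled CuH conjugate reduction sets the C4–H centre and gives a regiodefined silyl enol ether, which fluoride unmasks as an ammonium enolate that is alkylated only at C5 by the iodide end of 11 (tandem asymmetric conjugate reduction–enolate alkylation), the chain entering anti to the C4 ester to give the trans-2,3-disubstituted ketone, which is also the thermodynamic isomer at the epimerisable C5.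

Step 7
Reactants: 14 methyl (1R,2S)-2-{(3Z)-6-chloro-3-[(trimethylsilyl)methyl]hex-3-en-1-yl}-3-oxocyclohexane-1-carboxylate; 15 (methoxymethyl)triphenylphosphonium chloride
Product: 16 methyl (1R,2S)-2-{(3Z)-6-chloro-3-[(trimethylsilyl)methyl]hex-3-en-1-yl}-3-(methoxymethylidene)cyclohexane-1-carboxylate (E/Z mixture at the enol ether)
Conditions: 15, KN(SiMe3)2 (slight deficit), THF, 0 °C; then 14, −78 → 0 °C
Reagents that add atoms: 15 (methoxymethyl)triphenylphosphonium chloride, COC[P+](c1ccccc1)(c1ccccc1)c1ccccc1.[Cl-]
Why: Wittig olefination of the only ketone with the methoxymethylidene ylide gives the methyl enol ether while ester, chloride and allylsilane are inert, and using a cold ylide free of excess base limits epimerisation at C5 before the carbonyl that makes it labile is removed.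

Step 8
Reactants: 16 methyl (1R,2S)-2-{(3Z)-6-chloro-3-[(trimethylsilyl)methyl]hex-3-en-1-yl}-3-(methoxymethylidene)cyclohexane-1-carboxylate
Product: 18 methyl (1S,2R)-2-{(3Z)-6-chloro-3-[(trimethylsilyl)methyl]hex-3-en-1-yl}-3-(methoxymethylidene)-1-methylcyclohexane-1-carboxylate (E/Z mixture at the enol ether), via lithium ester enolate 17 (not isolated)
Conditions: LiN(i-Pr)2, THF, −78 °C; MeI, DMPU, −78 → −30 °C
Reagents that add atoms: iodomethane, CI
Why: In this ester enolate alkylation, allylic 1,3-strain from both the exocyclic enolate and the exocyclic enol ether forces the C5 chain axial, so iodomethane should attack C4 from the face anti to the chain and create the quaternary centre with methyl trans and ester cis to the chain.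

Step 9
Reactants: 18 methyl (1S,2R)-2-{(3Z)-6-chloro-3-[(trimethylsilyl)methyl]hex-3-en-1-yl}-3-(methoxymethylidene)-1-methylcyclohexane-1-carboxylate
Product: 19 methyl (1S,4aS,5S,8aR)-5-(2-chloroethyl)-4a-(dimethoxymethyl)-1-methyl-6-methylidenedecahydronaphthalene-1-carboxylate
Conditions: reticulated vitreous carbon anode, Pt cathode, undivided cell, constant current, LiClO4 (0.1 M), 2,6-lutidine, MeOH/THF, rt, slightly more than 2 F/mol
Reagents that add atoms: methanol, CO
Why: One-electron oxidation of the enol ether (or of the allylsilane, which leads to the same bond) gives a radical cation electrophilic at C10; C9, the γ-carbon of the allylsilane, attacks it, a second electron is removed, the β-silyl cation at C8 loses its silyl group to methanol to give the C8(17) methylene, and the C20 oxocarbenium ion is trapped by methanol as the dimethyl acetal. The closest known reaction type is the intramolecular anodic coupling of enol ether radical cations with allylsilanes, which is established for six-membered rings and for quaternary carbons. Ring B closes in a 6-exo mode with respect to the C10=C20 bond, while the C8=C9 bond lies inside the forming ring (6-endo with respect to the allylsilane). C10 is controlled by ring A: with the C5 tether equatorial the C19 ester is axial and shields the β face of C10, so C9 bonds equatorially from the α side and C20 turns into the axial β position (trans-decalin); C9 is controlled by the (Z)-allylsilane geometry, which places C11 equatorial in the chair transition state. The step needs chemoselective oxidation (ester, chloride and the new 1,1-disubstituted alkene are not oxidised at the working potential), six- over five-membered closure (secured by the allylsilane polarity, since only attack through C9 gives the β-silyl cation) and fast methanol capture of the oxocarbenium ion (methanol as co-solvent, 2,6-lutidine as buffer).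

Step 10
Reactants: 19 methyl (1S,4aS,5S,8aR)-5-(2-chloroethyl)-4a-(dimethoxymethyl)-1-methyl-6-methylidenedecahydronaphthalene-1-carboxylate
Product: 20 methyl (1S,4aS,5S,8aR)-5-(2-chloroethyl)-4a-formyl-1-methyl-6-methylidenedecahydronaphthalene-1-carboxylate
Conditions: TsOH·H2O (cat.), acetone/H2O, rt
Reagents that add atoms: water, O
Why: Acid-catalysed acetal hydrolysis frees the neopentyl C20 aldehyde, which cannot epimerise because C10 is quaternary, and the mild sulfonic acid catalysis is chosen so that the 8(17)-alkene does not migrate.

Step 11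
Reactants: 20 methyl (1S,4aS,5S,8aR)-5-(2-chloroethyl)-4a-formyl-1-methyl-6-methylidenedecahydronaphthalene-1-carboxylate
Product: 22 methyl (1S,4aS,5S,8aR)-4a-[(acetyloxy)methyl]-5-(2-chloroethyl)-1-methyl-6-methylidenedecahydronaphthalene-1-carboxylate, via hydroxy ester 21 (not isolated)
Conditions: NaBH(OAc)3, AcOH, CH2Cl2, rt; then pyridine, Ac2O, DMAP, 0 °C → rt
Reagents that add atoms: acetic anhydride, CC(=O)OC(C)=O
Why: Chemoselective hydride reduction of the aldehyde by the acyloxyborohydride in an acidic medium avoids a free alkoxide that would close the δ-lactone onto the syn-axial C19 ester, and DMAP-catalysed acetylation in the same flask caps the C20 alcohol while ester, chloride and alkene stay inert.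

Step 12
Reactants: 22 methyl (1S,4aS,5S,8aR)-4a-[(acetyloxy)methyl]-5-(2-chloroethyl)-1-methyl-6-methylidenedecahydronaphthalene-1-carboxylate
Product: 23 methyl (1S,4aS,5S,8aR)-4a-[(acetyloxy)methyl]-5-(2-iodoethyl)-1-methyl-6-methylidenedecahydronaphthalene-1-carboxylate
Conditions: NaI, butan-2-one, 80 °C
Reagents that add atoms: sodium iodide, [Na+].[I-]
Why: Finkelstein halide exchange (SN2) at the unhindered primary C12 chloride is driven by precipitation of NaCl and does not touch acetate, ester or alkene.

Step 13
Reactants: 23 methyl (1S,4aS,5S,8aR)-4a-[(acetyloxy)methyl]-5-(2-iodoethyl)-1-methyl-6-methylidenedecahydronaphthalene-1-carboxylate; 24 3-bromofuran-2(5H)-one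
Product: 26 methyl (1S,4aS,5S,8aR)-4a-[(acetyloxy)methyl]-1-methyl-6-methylidene-5-[2-(2-oxo-2,5-dihydrofuran-3-yl)ethyl]decahydronaphthalene-1-carboxylate (CNP0104712.1), via alkylzinc iodide 25 (not isolated)
Conditions: Zn dust (activated with Me3SiCl and BrCH2CH2Br), LiCl, THF, 40 °C; then 24, PdCl2(dppf) (5 mol%), THF/DMF, rt
Reagents that add atoms: 24 3-bromofuran-2(5H)-one, O=C1OCC=C1Br
Why: Zinc insertion into the primary C–I bond gives an alkylzinc iodide that tolerates both esters, and Negishi cross-coupling with the electron-poor α-bromobutenolide forms the C12–C13 bond without creating or disturbing any stereocentre, the wide-bite-angle ligand favouring reductive elimination over β-hydride elimination.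

**Compound list**

1 | 2,3-dihydrofuran | C1=COCC1 | starting material
2 | oxirane | C1CO1 | starting material
3 | 5-lithio-2,3-dihydrofuran | [Li]C1=CCCO1 | intermediate
4 | lithium 2-(4,5-dihydrofuran-2-yl)ethanolate | [Li+].[O-]CCC1=CCCO1 | intermediate
5 | tert-butyl[2-(4,5-dihydrofuran-2-yl)ethoxy]dimethylsilane | CC(C)(C)[Si](C)(C)OCCC1=CCCO1 | intermediate
6 | (trimethylsilyl)methylmagnesium chloride | C[Si](C)(C)C[Mg]Cl | starting material
7 | (3Z)-6-[(tert-butyldimethylsilyl)oxy]-4-[(trimethylsilyl)methyl]hex-3-en-1-ol | CC(C)(C)[Si](C)(C)OCC/C(C[Si](C)(C)C)=C/CCO | intermediate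
8 | (3Z)-6-[(tert-butyldimethylsilyl)oxy]-4-[(trimethylsilyl)methyl]hex-3-en-1-yl methanesulfonate | CC(C)(C)[Si](C)(C)OCC/C(C[Si](C)(C)C)=C/CCOS(C)(=O)=O | intermediate
9 | tert-butyl{[(3Z)-6-chloro-3-[(trimethylsilyl)methyl]hex-3-en-1-yl]oxy}dimethylsilane | CC(C)(C)[Si](C)(C)OCC/C(C[Si](C)(C)C)=C/CCCl | intermediate
10 | (3Z)-6-chloro-3-[(trimethylsilyl)methyl]hex-3-en-1-ol | OCC/C(C[Si](C)(C)C)=C/CCCl | intermediate
11 | (3Z)-6-chloro-1-iodo-3-[(trimethylsilyl)methyl]hex-3-ene | ICC/C(C[Si](C)(C)C)=C/CCCl | intermediate
12 | methyl 3-oxocyclohex-1-ene-1-carboxylate | COC(=O)C1=CC(=O)CCC1 | starting material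
13 | methyl (1R)-3-{[dimethyl(phenyl)silyl]oxy}cyclohex-2-ene-1-carboxylate | COC(=O)[C@@H]1CCCC(O[Si](C)(C)c2ccccc2)=C1 | intermediate
14 | methyl (1R,2S)-2-{(3Z)-6-chloro-3-[(trimethylsilyl)methyl]hex-3-en-1-yl}-3-oxocyclohexane-1-carboxylate | O=C1CCC[C@@H](C(=O)OC)[C@@H]1CC/C(C[Si](C)(C)C)=C/CCCl | intermediate
15 | (methoxymethyl)triphenylphosphonium chloride | COC[P+](c1ccccc1)(c1ccccc1)c1ccccc1.[Cl-] | starting material
16 | methyl (1R,2S)-2-{(3Z)-6-chloro-3-[(trimethylsilyl)methyl]hex-3-en-1-yl}-3-(methoxymethylidene)cyclohexane-1-carboxylate, E/Z mixture at the enol ether | COC=C1CCC[C@@H](C(=O)OC)[C@@H]1CC/C(C[Si](C)(C)C)=C/CCCl | intermediate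
17 | lithium ester enolate of 16 (C5 configured as in 16) | COC=C1CCCC(=C(OC)O[Li])[C@@H]1CC/C(C[Si](C)(C)C)=C/CCCl | intermediate
18 | methyl (1S,2R)-2-{(3Z)-6-chloro-3-[(trimethylsilyl)methyl]hex-3-en-1-yl}-3-(methoxymethylidene)-1-methylcyclohexane-1-carboxylate, E/Z mixture at the enol ether | COC=C1CCC[C@](C)(C(=O)OC)[C@@H]1CC/C(C[Si](C)(C)C)=C/CCCl | intermediate
19 | methyl (1S,4aS,5S,8aR)-5-(2-chloroethyl)-4a-(dimethoxymethyl)-1-methyl-6-methylidenedecahydronaphthalene-1-carboxylate | C=C1CC[C@@H]2[C@](C(OC)OC)(CCC[C@]2(C)C(=O)OC)[C@H]1CCCl | intermediate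
20 | methyl (1S,4aS,5S,8aR)-5-(2-chloroethyl)-4a-formyl-1-methyl-6-methylidenedecahydronaphthalene-1-carboxylate | C=C1CC[C@@H]2[C@](C=O)(CCC[C@]2(C)C(=O)OC)[C@H]1CCCl | intermediate
21 | methyl (1S,4aS,5S,8aR)-5-(2-chloroethyl)-4a-(hydroxymethyl)-1-methyl-6-methylidenedecahydronaphthalene-1-carboxylate | C=C1CC[C@@H]2[C@](CO)(CCC[C@]2(C)C(=O)OC)[C@H]1CCCl | intermediate
22 | methyl (1S,4aS,5S,8aR)-4a-[(acetyloxy)methyl]-5-(2-chloroethyl)-1-methyl-6-methylidenedecahydronaphthalene-1-carboxylate | C=C1CC[C@@H]2[C@](COC(C)=O)(CCC[C@]2(C)C(=O)OC)[C@H]1CCCl | intermediate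
23 | methyl (1S,4aS,5S,8aR)-4a-[(acetyloxy)methyl]-5-(2-iodoethyl)-1-methyl-6-methylidenedecahydronaphthalene-1-carboxylate | C=C1CC[C@@H]2[C@](COC(C)=O)(CCC[C@]2(C)C(=O)OC)[C@H]1CCI | intermediate
24 | 3-bromofuran-2(5H)-one | O=C1OCC=C1Br | starting material
25 | alkylzinc iodide from 23 (iodozincio group at C12) | C=C1CC[C@@H]2[C@](COC(C)=O)(CCC[C@]2(C)C(=O)OC)[C@H]1CC[Zn]I | intermediate
26 | methyl (1S,4aS,5S,8aR)-4a-[(acetyloxy)methyl]-1-methyl-6-methylidene-5-[2-(2-oxo-2,5-dihydrofuran-3-yl)ethyl]decahydronaphthalene-1-carboxylate | C=C1CC[C@@H]2[C@](COC(C)=O)(CCC[C@]2(C)C(=O)OC)[C@H]1CCC1=CCOC1=O | target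

**Step count**

Total: 13 steps. Longest linear sequence: 13 steps (1 to 26 through steps 1–13; 12, 15 and 24 enter as purchased materials).

**Steps most likely to fail**

Step 9 (anodic ring closure). Three processes may compete:
- closure through the ring A conformer with an axial tether, which would give the cis-fused decalin;
- loss of the silyl group or methanol capture of the radical cation before the C9–C10 bond forms;
- capture of the C20 oxocarbenium ion by the neighbouring C19 ester carbonyl instead of methanol.

The fallback closes ring B by an ionic, Lewis-acid route and sets out from keto ester 14. Corey–Chaykovsky methylenation with the sulfoxonium ylide (Me3S(O)I, NaH, DMSO) should deliver the methylene equatorially and give the spiro-epoxide F1 with its oxygen axial. Ester enolate methylation as in step 8 (LiN(i-Pr)2, MeI) would then give the C4-methylated spiro-epoxide F2. Et2AlCl in CH2Cl2 at −78 °C should open the epoxide at the tertiary C10 with attack by C9 of the allylsilane and loss of the silyl group (epoxide-initiated cation–olefin cyclisation terminated by an allylsilane). This gives the C20 alcohol directly, and the route is rejoined at hydroxy ester 21, which is acetylated at once as in step 11; steps 7, 9 and 10 are bypassed.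

Step 6 (conjugate reduction and C5 alkylation). The reduction may show insufficient enantioselectivity or deliver hydride to the wrong alkene carbon. In the alkylation, the unactivated iodide may react slowly in the SN2 sense, which leaves room for:
- E2 elimination;
- proton transfer between enolate and product, leading to over-alkylation and loss of regiocontrol;
- fluoride attack on the allylsilane.

The fallback makes C5 more acidic so that a mild base and a soft, stabilised enolate can be used. Silyl enol ether 13, made as in step 6, would be sulfenylated regiospecifically with PhSCl (CH2Cl2, −78 °C) to the α-phenylsulfanyl ketone F3. Alkylation of its enolate with iodide 11 (NaH, DMF, 0 °C → rt) would give the quaternary sulfide F4. Reductive removal of sulfur with SmI2 (THF/MeOH, −78 °C) and base equilibration at C5 (DBU) would return keto ester 14.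

Step 11 (reduction and acetylation at C20). The C20 hydroxyl, or its borate, may close onto the syn-axial C19 methyl ester with loss of methanol before it is acetylated (intramolecular transesterification). The fallback accepts this ring closure and reopens it under conditions in which the carboxylate cannot re-close. From aldehyde 20, NaBH4 in MeOH followed by warming would deliberately give the 19,20-lactone F5. LiOH in THF/H2O would open it to the lithium hydroxy-carboxylate F6. O-Methylation of the carboxylate with MeI in DMF (no alkoxide present) and immediate acetylation in the same flask (Ac2O, pyridine, DMAP) would give acetate 22.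

**Further compounds**

F1 | step 9 | methyl 4-{(3Z)-6-chloro-3-[(trimethylsilyl)methyl]hex-3-en-1-yl}-1-oxaspiro[2.5]octane-5-carboxylate (ring centres as in 14; oxirane oxygen axial, on the face of the C5 chain) | C1O[C@@]12CCC[C@@H](C(=O)OC)[C@@H]2CC/C(C[Si](C)(C)C)=C/CCCl
F2 | step 9 | methyl 4-{(3Z)-6-chloro-3-[(trimethylsilyl)methyl]hex-3-en-1-yl}-5-methyl-1-oxaspiro[2.5]octane-5-carboxylate (methyl trans to the chain; oxirane as in F1) | C1O[C@@]12CCC[C@](C)(C(=O)OC)[C@@H]2CC/C(C[Si](C)(C)C)=C/CCCl
F3 | step 6 | methyl (1S)-3-oxo-2-(phenylsulfanyl)cyclohexane-1-carboxylate (same spatial arrangement at C1 as in 13; both C2 epimers) | O=C1CCC[C@@H](C(=O)OC)C1Sc1ccccc1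
F4 | step 6 | methyl 2-{(3Z)-6-chloro-3-[(trimethylsilyl)methyl]hex-3-en-1-yl}-3-oxo-2-(phenylsulfanyl)cyclohexane-1-carboxylate (C1 as in F3; both C2 epimers) | O=C1CCC[C@@H](C(=O)OC)C1(Sc1ccccc1)CC/C(C[Si](C)(C)C)=C/CCCl
F5 | step 11 | 19,20-lactone of 21 (δ-lactone between the C19 carboxyl and the C20 oxygen) | C=C1CC[C@@H]2[C@](CO3)(CCC[C@]2(C)C3=O)[C@H]1CCCl
F6 | step 11 | lithium (1S,4aS,5S,8aR)-5-(2-chloroethyl)-4a-(hydroxymethyl)-1-methyl-6-methylidenedecahydronaphthalene-1-carboxylate | C=C1CC[C@@H]2[C@](CO)(CCC[C@]2(C)C(=O)[O-])[C@H]1CCCl.[Li+]
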